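**One-step world.** In a one-step world each electrophile that reacts uses one nucleophile and sets free one acid, and that acid, unless the scavenger takes it, holds a second nucleophile as protonated nucleophile, so every turnover costs two bases and the reaction stalls once the scavenger is spent. The flask's reserve is 50.0%: that is the scavenger charge divided by two, as a share of the electrophile charged.

| flask | electrophile | protonated nucleophile | gas | scavenger | remark | time |
|---|---|---|---|---|---|---|
| blue | 0.025 M | 0.030 M | 10 mM (held) | 0.035 M | run made earlier |  |
| teal | 0.025 M | 0.030 M | 10 mM (held) | 0.055 M | run made earlier |  |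
| flask | 0.025 M | 0.0300 M | 10 mM (held) | 0.0250 M |  | 2.0 h |

| run | time / min | electrophile / % | target / % |
|---|---|---|---|
| blue | 6.00 | 89.1 | 9.5 |
| blue | 10.0 | 80.1 | 18.6 |
| blue | 15.0 | 69.9 | 24.5 |
| blue | 25.0 | 54.2 | 35.2 |
| blue | 40.0 | 35.9 | 42.5 |
| blue | 80.0 | 13.1 | 50.7 |
| teal | 6.00 | 87.2 | 11.8 |
| teal | 10.0 | 76.0 | 21.4 |
| teal | 15.0 | 64.1 | 28.3 |
| teal | 25.0 | 47.5 | 40.7 |
| teal | 40.0 | 29.4 | 48.6 |
| teal | 80.0 | 8.4 | 56.6 |

(readings scatter by 0.5 percentage points)

- at the start none of the gas is in solution
- the earlier runs do not show how much of nucleophile is bound; that part of a forecast is a guess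

- part of the electrophile that has reacted at 2.0 h
- share of free nucleophile in free nucleophile and protonated nucleophile together, at 2.0 h

**Two ways.** By the balance, the flask's electrophile should stop at its reserve and the blue run at 70.0%. My second way read the decay as pseudo-first-order: the early slopes were 0.0262 min⁻¹ in blue and 0.0320 min⁻¹ in teal, and a straight line in scavenger, extended to the flask, gave 0.0233 min⁻¹, hence 93.9% reacted at 2.0 h.

**Which cheats.** The two parted, 93.9% against 50.0%, and I took the one-step world beneath the balance to be the cheat, because by 80.0 min the blue run had lost 86.9% of its electrophile while its target stood at 50.7%, which left 36.2% in some product I could not count, so these readings did not show whether blue had passed its reserve. The electrophile's late slope in blue read 0.0252 min⁻¹, whichever routes it held. The balance books no taker of acid besides the scavenger, yet gas held at 10 mM keeps entering, so I suspected a base coming from it. I committed to 93.9% and expected a free share far from zero, without a figure.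

**The result.** The forecast gave 90% and 20%, holding that “released protons load the scavenger, which is nearly exhausted late on”. The flask gave 93.6% and 75.1%.

    electrophile + nucleophile → acid set free + target (k = 0.0310 M⁻¹ s⁻¹)
    nucleophile + acid set free ⇌ protonated nucleophile, settled at all times (K = 1200 M⁻¹)
    acid set free + free base ⇌ salt of the base (K = 1.00 × 10⁶ M⁻¹, k = 0.630 M⁻¹ s⁻¹)
    gas ⇌ free base, rate k4*(csat - [free base]) (kL = 0.00100 s⁻¹)
    electrophile + target → side product (k = 0.0120 M⁻¹ s⁻¹)
    nucleophile + acid set free ⇌ idle adduct, settled at all times (K = 28.0 M⁻¹)
    acid set free + scavenger → scavenged by-product (k = 1.10 M⁻¹ s⁻¹)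

**Reserve checked.** Each side product counts as two electrophile, one of which came through the target, so the flask's turnover at 2.00 h was 71.3% of the electrophile charged, past its reserve of 50.0%, with scavenger down to 0.178% of its charge and salt of the base at 0.0195 M. The neighbour flask, charged with 0.043 M of scavenger, has a reserve of 86.0%, and its turnover of 76.4% stayed below that; it kept 7.35% of its scavenger, held 0.00841 M of salt of the base, and showed a free share of 92.9%.

The readings stem from a simulated flask with made-up constants; noise was put on by code.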